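**Retrosynthetic overview**
1. C3–C4 (14-membered carbocycle, closed last): Nozaki–Hiyama–Kishi addition of the C4 alkenyl iodide to the C3 aldehyde; C3 is then fixed as R by oxidation and CBS reduction.
2. ε-Lactone (7-membered ring, closed first): 7-exo opening of an 11R,12R epoxide at C12 by the C16 carboxylic acid (inversion gives 12S and frees the 11R hydroxyl for acetylation); the exocyclic methylene comes from the second malonate carboxyl by decarboxylative Mannich methylenation.
3. C1–C15: organocatalytic Michael addition of dimethyl malonate to a C1=C2 enal (sets 1S); the enal comes from cross-metathesis with crotonaldehyde.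
4. C13–C14: allyl Grignard displacement of an epoxy triflate; the epoxide comes from Sharpless epoxidation of the allylic alcohol made by SeO2 oxidation.
5. C5–C6 and the 4E iodoalkene: neryl bromide (7Z olefin from nerol) plus propynyl Grignard, then hydrozirconation–iodination.

Assumption: locants C1–C20 in the text follow cembrane numbering of the target (C1 = ring CH bearing C15, C3 = carbinol, C11 = CH–OAc, C12 = lactone C–O, C16 = lactone C=O, C17 = exocyclic CH2); simple atom-donating reagents are given by name and SMILES in the step lines and carry no number.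

**Route**

Step 1
Reactants: 1 nerol
Product: 2 (2Z)-1-bromo-3,7-dimethylocta-2,6-diene (neryl bromide)
Conditions: PBr3 (0.4 equiv), pyridine (cat.), Et2O, −10 °C
Reagents that add atoms: phosphorus tribromide, BrP(Br)Br
Why: PBr3 bromination (SN2 on the alkyl phosphite) converts the primary allylic alcohol into the bromide at low temperature without allylic transposition or loss of the Z geometry.

Step 2
Reactants: 2 neryl bromide; 3 prop-1-yn-1-ylmagnesium bromide
Product: 4 (5Z)-6,10-dimethylundeca-5,9-dien-2-yne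
Conditions: CuBr·SMe2 (5 mol%), THF, 0 → 40 °C
Reagents that add atoms: none
Why: Copper-catalysed alkynyl Grignard–allyl bromide coupling proceeds by SN2 attack at the unhindered primary carbon and gives the skipped enyne with the Z olefin of nerol intact.

Step 3
Reactants: 4 skipped enyne
Product: 6 (2E,5Z)-2-iodo-6,10-dimethylundeca-2,5,9-triene, via alkenylzirconocene chloride 5 (not isolated)
Conditions: Cp2Zr(H)Cl (2.5 equiv), THF, 50 °C; then I2, 0 °C
Reagents that add atoms: iodine, [I][I]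
Why: Hydrozirconation is a syn addition that, after equilibration with excess Cp2Zr(H)Cl, puts zirconium on the less hindered methyl-bearing alkyne carbon, and iodinolysis with retention gives the E iodoalkene that later becomes the 4E olefin.

Step 4
Reactants: 6 iodotriene
Product: 7 (2E,6Z,9E)-10-iodo-2,6-dimethylundeca-2,6,9-trien-1-ol
Conditions: SeO2 (0.3 equiv), t-BuOOH (3 equiv), salicylic acid (0.1 equiv), CH2Cl2, 0 °C → rt
Reagents that add atoms: tert-butyl hydroperoxide, CC(C)(C)OO (stoichiometric oxygen source, delivered through catalytic SeO2)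
Why: Riley allylic oxidation (ene reaction then 2,3-sigmatropic shift) attacks the most electron-rich and accessible terminal trisubstituted olefin and hydroxylates its E methyl group, while the iodoalkene is deactivated.

Step 5
Reactants: 7 allylic alcohol
Product: 8 [(2R,3R)-3-[(3Z,6E)-7-iodo-3-methylocta-3,6-dien-1-yl]-2-methyloxiran-2-yl]methanol
Conditions: Ti(OiPr)4 (10 mol%), D-(−)-diethyl tartrate (12 mol%), t-BuOOH, 4 Å molecular sieves, CH2Cl2, −20 °C
Reagents that add atoms: tert-butyl hydroperoxide, CC(C)(C)OO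
Why: Katsuki–Sharpless asymmetric epoxidation is directed by the allylic hydroxyl so only this olefin reacts, and D-(−)-diethyl tartrate delivers oxygen to the face that gives the 2R,3R epoxide (C12 R and C11 R).

Step 6
Reactants: 8 epoxy alcohol; 9 allylmagnesium bromide
Product: 11 (2R,3R)-2-(but-3-en-1-yl)-3-[(3Z,6E)-7-iodo-3-methylocta-3,6-dien-1-yl]-2-methyloxirane, via epoxy triflate 10 (not isolated)
Conditions: Tf2O, 2,6-lutidine, CH2Cl2, −78 °C; then 9 (3 equiv), CuBr·SMe2 (10 mol%), THF, −78 → −40 °C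
Reagents that add atoms: none
Why: The primary triflate is displaced in an SN2 coupling by the allyl copper/Grignard reagent at −78 °C much faster than the trisubstituted epoxide or the alkenyl iodide can react, so both epoxide stereocentres are carried through unchanged.

Step 7
Reactants: 11 alkenyl epoxide; 12 (E)-but-2-enal
Product: 13 (2E)-5-[(2R,3R)-3-[(3Z,6E)-7-iodo-3-methylocta-3,6-dien-1-yl]-2-methyloxiran-2-yl]pent-2-enal
Conditions: second-generation Hoveyda–Grubbs catalyst RuCl2(SIMes)(=CH–C6H4-2-OiPr) (5 mol%), 12 (5 equiv), CH2Cl2, 40 °C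
Reagents that add atoms: none
Why: Olefin cross-metathesis of the terminal alkene with excess crotonaldehyde gives the thermodynamically favoured E enal, the trisubstituted olefins and the hindered iodoalkene being inert to the ruthenium carbene.

Step 8
Reactants: 13 enal; 14 dimethyl malonate
Product: 16 dimethyl 2-[(3S)-1,1-dimethoxy-5-[(2R,3R)-3-[(3Z,6E)-7-iodo-3-methylocta-3,6-dien-1-yl]-2-methyloxiran-2-yl]pentan-3-yl]propanedioate, via Michael aldehyde 15 (not isolated)
Conditions: (R)-α,α-bis[3,5-bis(trifluoromethyl)phenyl]prolinol trimethylsilyl ether (10 mol%), EtOH, 0 °C → rt; then HC(OMe)3, PPTS (cat.), MeOH, 0 °C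
Reagents that add atoms: trimethyl orthoformate, COC(OC)OC
Why: Iminium-ion (Jørgensen–Hayashi) catalysis, in which the R catalyst blocks one face of the E iminium ion so that malonate adds to C1 from the other face and sets C1 as S by catalyst control, after which the aldehyde is masked as its dimethyl acetal.

Step 9
Reactants: 16 acetal malonate
Product: 17 2-[(3S)-1,1-dimethoxy-5-[(2R,3R)-3-[(3Z,6E)-7-iodo-3-methylocta-3,6-dien-1-yl]-2-methyloxiran-2-yl]pentan-3-yl]propanedioic acid
Conditions: LiOH·H2O, THF/MeOH/H2O, rt; then 10% aq. citric acid, 0 °C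
Reagents that add atoms: lithium hydroxide, [Li+].[OH-]
Why: Saponification of both methyl esters leaves the epoxide, acetal and iodoalkene untouched and gives the malonic acid after mild acidification.

Step 10
Reactants: 17 epoxy malonic acid
Product: 19 (4S,7S)-4-(2,2-dimethoxyethyl)-7-[(1R,4Z,7E)-1-hydroxy-8-iodo-4-methylnona-4,7-dien-1-yl]-7-methyl-3-methylideneoxepan-2-one, via carboxy lactone 18 (not isolated)
Conditions: camphorsulfonic acid (10 mol%), CH2Cl2, 0 °C → rt; then Et2NH, 37% aq. CH2O, THF, 0 → 45 °C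
Reagents that add atoms: formaldehyde, C=O
Why: Acid-catalysed 7-exo epoxide opening by a carboxylic acid takes place at the tertiary C12 with inversion (12R epoxide carbon becomes the 12S lactone carbon, C11 stays R), and the remaining malonic carboxyl is then exchanged for the exocyclic methylene by decarboxylative Mannich methylenation.

Step 11
Reactants: 19 hydroxy lactone
Product: 20 (1R,4Z,7E)-1-[(2S,5S)-5-(2,2-dimethoxyethyl)-2-methyl-6-methylidene-7-oxooxepan-2-yl]-8-iodo-4-methylnona-4,7-dien-1-yl acetate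
Conditions: Ac2O, pyridine, DMAP (cat.), CH2Cl2, rt
Reagents that add atoms: acetic anhydride, CC(=O)OC(C)=O
Why: DMAP-catalysed acylation of the only free hydroxyl gives the C11 acetate.

Step 12
Reactants: 20 acetal acetate
Product: 21 (1R,4Z,7E)-8-iodo-4-methyl-1-[(2S,5S)-2-methyl-6-methylidene-7-oxo-5-(2-oxoethyl)oxepan-2-yl]nona-4,7-dien-1-yl acetate
Conditions: PPTS (cat.), acetone/H2O (9:1), 50 °C
Reagents that add atoms: water, O
Why: Mild acid hydrolysis of the dimethyl acetal unveils the aldehyde without touching the acetate, the α-methylene lactone or the skipped diene.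

Step 13
Reactants: 21 iodo aldehyde
Product: 22 (1S,4E,7Z,11R,12S)-11-acetoxy-3-hydroxycembra-4,7,15(17)-trien-16,12-olide as a mixture of C3 epimers
Conditions: CrCl2 (10 equiv), NiCl2 (0.2 equiv), DMSO/THF (3:1), 0.002 M, rt
Reagents that add atoms: none
Why: Nozaki–Hiyama–Kishi reaction, in which nickel-catalysed insertion of divalent chromium into the alkenyl iodide with retention of olefin geometry and chemoselective addition to the aldehyde closes the 14-membered ring under high dilution; C3 is formed without reliable control here and is corrected in steps 14 and 15.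

Step 14
Reactants: 22 macrocyclic allylic alcohol
Product: 23 (1S,4E,7Z,11R,12S)-11-acetoxy-3-oxocembra-4,7,15(17)-trien-16,12-olide
Conditions: Dess–Martin periodinane, NaHCO3, CH2Cl2, 0 °C → rt
Reagents that add atoms: none
Why: Dess–Martin oxidation of the allylic alcohol gives the macrocyclic enone and removes the uncontrolled C3 stereocentre.

Step 15
Reactants: 23 macrocyclic enone
Product: 24 (1S,3R,4E,7Z,11R,12S)-11-acetoxy-3-hydroxycembra-4,7,15(17)-trien-16,12-olide (target, CNP0130972.7)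
Conditions: (S)-2-methyl-CBS-oxazaborolidine (1 equiv), catecholborane (1.5 equiv), toluene, −78 °C
Reagents that add atoms: none
Why: Corey–Bakshi–Shibata reduction, in which the S oxazaborolidine treats the α-methylalkenyl group as the large substituent and delivers hydride to the face that gives the 3R allylic alcohol by reagent control, while catecholborane at −78 °C leaves the lactone and acetate untouched.

**Compound list**
1 | nerol, (2Z)-3,7-dimethylocta-2,6-dien-1-ol | CC(C)=CCC/C(C)=C\CO | starting material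
2 | neryl bromide, (2Z)-1-bromo-3,7-dimethylocta-2,6-diene | CC(C)=CCC/C(C)=C\CBr | intermediate
3 | prop-1-yn-1-ylmagnesium bromide | CC#C[Mg]Br | starting material
4 | (5Z)-6,10-dimethylundeca-5,9-dien-2-yne | CC#CC/C=C(/C)CCC=C(C)C | intermediate
5 | chlorobis(cyclopentadienyl)[(2E,5Z)-6,10-dimethylundeca-2,5,9-trien-2-yl]zirconium | C/C(=C\C/C=C(/C)CCC=C(C)C)[Zr](Cl)(C1C=CC=C1)C1C=CC=C1 | intermediate
6 | (2E,5Z)-2-iodo-6,10-dimethylundeca-2,5,9-triene | C/C(I)=C\C/C=C(/C)CCC=C(C)C | intermediate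
7 | (2E,6Z,9E)-10-iodo-2,6-dimethylundeca-2,6,9-trien-1-ol | OC/C(C)=C/CC/C(C)=C\C/C=C(\C)I | intermediate
8 | [(2R,3R)-3-[(3Z,6E)-7-iodo-3-methylocta-3,6-dien-1-yl]-2-methyloxiran-2-yl]methanol | OC[C@@]1(C)O[C@@H]1CC/C(C)=C\C/C=C(\C)I | intermediate
9 | allylmagnesium bromide | C=CC[Mg]Br | starting material
10 | [(2R,3R)-3-[(3Z,6E)-7-iodo-3-methylocta-3,6-dien-1-yl]-2-methyloxiran-2-yl]methyl trifluoromethanesulfonate | O=S(=O)(OC[C@@]1(C)O[C@@H]1CC/C(C)=C\C/C=C(\C)I)C(F)(F)F | intermediate
11 | (2R,3R)-2-(but-3-en-1-yl)-3-[(3Z,6E)-7-iodo-3-methylocta-3,6-dien-1-yl]-2-methyloxirane | C=CCC[C@@]1(C)O[C@@H]1CC/C(C)=C\C/C=C(\C)I | intermediate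
12 | (E)-but-2-enal (crotonaldehyde) | C/C=C/C=O | starting material
13 | (2E)-5-[(2R,3R)-3-[(3Z,6E)-7-iodo-3-methylocta-3,6-dien-1-yl]-2-methyloxiran-2-yl]pent-2-enal | O=C/C=C/CC[C@@]1(C)O[C@@H]1CC/C(C)=C\C/C=C(\C)I | intermediate
14 | dimethyl malonate | COC(=O)CC(=O)OC | starting material
15 | dimethyl 2-[(3S)-5-[(2R,3R)-3-[(3Z,6E)-7-iodo-3-methylocta-3,6-dien-1-yl]-2-methyloxiran-2-yl]-1-oxopentan-3-yl]propanedioate | O=CC[C@@H](C(C(=O)OC)C(=O)OC)CC[C@@]1(C)O[C@@H]1CC/C(C)=C\C/C=C(\C)I | intermediate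
16 | dimethyl 2-[(3S)-1,1-dimethoxy-5-[(2R,3R)-3-[(3Z,6E)-7-iodo-3-methylocta-3,6-dien-1-yl]-2-methyloxiran-2-yl]pentan-3-yl]propanedioate | COC(OC)C[C@@H](C(C(=O)OC)C(=O)OC)CC[C@@]1(C)O[C@@H]1CC/C(C)=C\C/C=C(\C)I | intermediate
17 | 2-[(3S)-1,1-dimethoxy-5-[(2R,3R)-3-[(3Z,6E)-7-iodo-3-methylocta-3,6-dien-1-yl]-2-methyloxiran-2-yl]pentan-3-yl]propanedioic acid | COC(OC)C[C@@H](C(C(=O)O)C(=O)O)CC[C@@]1(C)O[C@@H]1CC/C(C)=C\C/C=C(\C)I | intermediate
18 | (4S,7S)-4-(2,2-dimethoxyethyl)-7-[(1R,4Z,7E)-1-hydroxy-8-iodo-4-methylnona-4,7-dien-1-yl]-7-methyl-2-oxooxepane-3-carboxylic acid (both C3 epimers) | OC(=O)C1C(=O)O[C@@](C)(CC[C@H]1CC(OC)OC)[C@H](O)CC/C(C)=C\C/C=C(\C)I | intermediate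
19 | (4S,7S)-4-(2,2-dimethoxyethyl)-7-[(1R,4Z,7E)-1-hydroxy-8-iodo-4-methylnona-4,7-dien-1-yl]-7-methyl-3-methylideneoxepan-2-one | C=C1C(=O)O[C@@](C)(CC[C@H]1CC(OC)OC)[C@H](O)CC/C(C)=C\C/C=C(\C)I | intermediate
20 | (1R,4Z,7E)-1-[(2S,5S)-5-(2,2-dimethoxyethyl)-2-methyl-6-methylidene-7-oxooxepan-2-yl]-8-iodo-4-methylnona-4,7-dien-1-yl acetate | C=C1C(=O)O[C@@](C)(CC[C@H]1CC(OC)OC)[C@H](OC(C)=O)CC/C(C)=C\C/C=C(\C)I | intermediate
21 | (1R,4Z,7E)-8-iodo-4-methyl-1-[(2S,5S)-2-methyl-6-methylidene-7-oxo-5-(2-oxoethyl)oxepan-2-yl]nona-4,7-dien-1-yl acetate | C=C1C(=O)O[C@@](C)(CC[C@H]1CC=O)[C@H](OC(C)=O)CC/C(C)=C\C/C=C(\C)I | intermediate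
22 | (1S,4E,7Z,11R,12S)-11-acetoxy-3-hydroxycembra-4,7,15(17)-trien-16,12-olide, C3 epimer mixture | C=C1C(=O)O[C@@]2(C)CC[C@H]1CC(O)/C(C)=C/C/C=C(/C)CC[C@H]2OC(C)=O | intermediate
23 | (1S,4E,7Z,11R,12S)-11-acetoxy-3-oxocembra-4,7,15(17)-trien-16,12-olide | C=C1C(=O)O[C@@]2(C)CC[C@H]1CC(=O)/C(C)=C/C/C=C(/C)CC[C@H]2OC(C)=O | intermediate
24 | (1S,3R,4E,7Z,11R,12S)-11-acetoxy-3-hydroxycembra-4,7,15(17)-trien-16,12-olide | C=C1C(=O)O[C@@]2(C)CC[C@H]1C[C@@H](O)/C(C)=C/C/C=C(/C)CC[C@H]2OC(C)=O | target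

**Step count and risk**

Total step count: 15. Longest linear sequence: 15 steps (from nerol; compounds 3, 9, 12 and 14 enter as purchased reagents).

The three steps most likely to fail are steps 4, 6 and 10.

Step 4 (SeO2 oxidation may also attack the internal Z olefin or over-oxidise). The fallback sets out from 6 and comes back at 7, replacing the ene oxidation by cleavage and olefination of the terminal isopropylidene group. NBS in aqueous THF at 0 °C (van Tamelen conditions, selective for the terminal olefin) gives the racemic terminal bromohydrin (6Z,9E)-3-bromo-10-iodo-2,6-dimethylundeca-6,9-dien-2-ol F1. K2CO3 in MeOH closes it to the terminal epoxide 3-[(3Z,6E)-7-iodo-3-methylocta-3,6-dien-1-yl]-2,2-dimethyloxirane F2. H5IO6 in THF/H2O cleaves this to the aldehyde (4Z,7E)-8-iodo-4-methylnona-4,7-dienal F3. Horner–Wadsworth–Emmons olefination with triethyl 2-phosphonopropionate and NaH in THF gives the E enoate ethyl (2E,6Z,9E)-10-iodo-2,6-dimethylundeca-2,6,9-trienoate F4, and i-Bu2AlH in CH2Cl2 at −78 °C reduces it to 7.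

Step 6 (the triflate sits next to a fully substituted epoxide carbon, so displacement may be slow or the epoxide may open). The fallback sets out from 7 and comes back at 11, making the C13–C14 bond before the epoxide exists. CBr4 and PPh3 in CH2Cl2 at 0 °C give the allylic bromide (2E,6Z,9E)-1-bromo-10-iodo-2,6-dimethylundeca-2,6,9-triene F5. Allylmagnesium bromide 9 with Li2CuCl4 (cat.) in THF at −78 °C couples at the primary carbon to give the tetraene (2E,5Z,9E)-2-iodo-6,10-dimethyltetradeca-2,5,9,13-tetraene F6. A non-directed Shi epoxidation (D-fructose-derived ketone, KHSO5, K2CO3, MeCN/dimethoxymethane/buffer, 0 °C) then converts the E-C11=C12 olefin into the 2R,3R epoxide 11. The Z-C7=C8 olefin fits the spiro transition state less well, but some 7,8-epoxide is expected and must be removed by chromatography.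

Step 10 (the protonated epoxide may be captured by the C7=C8 olefin in a cation–olefin cyclisation, or by the acid at the wrong carbon, instead of closing the seven-membered lactone). The fallback sets out from 11 and comes back at 18: the tertiary C–O bond is made with water and the lactone by acylation of the resulting tertiary alcohol.
- HClO4 (cat.) in THF/H2O at 0 °C opens the epoxide at C12 with inversion, water outcompeting the internal olefin, to give the diol (5S,6R,9Z,12E)-13-iodo-5,9-dimethyltetradeca-1,9,12-triene-5,6-diol F7.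
- Cross-metathesis with 12 as in step 7 gives the enal (2E,6S,7R,10Z,13E)-6,7-dihydroxy-14-iodo-6,10-dimethylpentadeca-2,10,13-trienal F8.
- The Michael addition of 14 as in step 8 gives the aldehyde dimethyl 2-[(3S,6S,7R,10Z,13E)-6,7-dihydroxy-14-iodo-6,10-dimethyl-1-oxopentadeca-10,13-dien-3-yl]propanedioate F9, which is acetalised without isolation to dimethyl 2-[(3S,6S,7R,10Z,13E)-6,7-dihydroxy-14-iodo-1,1-dimethoxy-6,10-dimethylpentadeca-10,13-dien-3-yl]propanedioate F10.
- LiOH as in step 9 gives the malonic acid 2-[(3S,6S,7R,10Z,13E)-6,7-dihydroxy-14-iodo-1,1-dimethoxy-6,10-dimethylpentadeca-10,13-dien-3-yl]propanedioic acid F11.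
- N,N'-dicyclohexylcarbodiimide in CH2Cl2 at rt dehydrates the malonic acid to a carboxyketene, which is trapped by the tertiary C12 hydroxyl through a seven-membered transition state (the secondary hydroxyl would need an eight-membered ring) to give 18. Step 10 then continues with the Mannich methylenation.

**Further compounds**
F1 | step 4 | (6Z,9E)-3-bromo-10-iodo-2,6-dimethylundeca-6,9-dien-2-ol (racemic) | CC(C)(O)C(Br)CC/C(C)=C\C/C=C(\C)I
F2 | step 4 | 3-[(3Z,6E)-7-iodo-3-methylocta-3,6-dien-1-yl]-2,2-dimethyloxirane (racemic) | CC1(C)OC1CC/C(C)=C\C/C=C(\C)I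
F3 | step 4 | (4Z,7E)-8-iodo-4-methylnona-4,7-dienal | O=CCC/C(C)=C\C/C=C(\C)I
F4 | step 4 | ethyl (2E,6Z,9E)-10-iodo-2,6-dimethylundeca-2,6,9-trienoate | CCOC(=O)/C(C)=C/CC/C(C)=C\C/C=C(\C)I
F5 | step 6 | (2E,6Z,9E)-1-bromo-10-iodo-2,6-dimethylundeca-2,6,9-triene | BrC/C(C)=C/CC/C(C)=C\C/C=C(\C)I
F6 | step 6 | (2E,5Z,9E)-2-iodo-6,10-dimethyltetradeca-2,5,9,13-tetraene | C=CCC/C(C)=C/CC/C(C)=C\C/C=C(\C)I
F7 | step 10 | (5S,6R,9Z,12E)-13-iodo-5,9-dimethyltetradeca-1,9,12-triene-5,6-diol | C=CCC[C@](C)(O)[C@H](O)CC/C(C)=C\C/C=C(\C)I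
F8 | step 10 | (2E,6S,7R,10Z,13E)-6,7-dihydroxy-14-iodo-6,10-dimethylpentadeca-2,10,13-trienal | O=C/C=C/CC[C@](C)(O)[C@H](O)CC/C(C)=C\C/C=C(\C)I
F9 | step 10 | dimethyl 2-[(3S,6S,7R,10Z,13E)-6,7-dihydroxy-14-iodo-6,10-dimethyl-1-oxopentadeca-10,13-dien-3-yl]propanedioate | O=CC[C@@H](C(C(=O)OC)C(=O)OC)CC[C@](C)(O)[C@H](O)CC/C(C)=C\C/C=C(\C)I
F10 | step 10 | dimethyl 2-[(3S,6S,7R,10Z,13E)-6,7-dihydroxy-14-iodo-1,1-dimethoxy-6,10-dimethylpentadeca-10,13-dien-3-yl]propanedioate | COC(OC)C[C@@H](C(C(=O)OC)C(=O)OC)CC[C@](C)(O)[C@H](O)CC/C(C)=C\C/C=C(\C)I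
F11 | step 10 | 2-[(3S,6S,7R,10Z,13E)-6,7-dihydroxy-14-iodo-1,1-dimethoxy-6,10-dimethylpentadeca-10,13-dien-3-yl]propanedioic acid | COC(OC)C[C@@H](C(C(=O)O)C(=O)O)CC[C@](C)(O)[C@H](O)CC/C(C)=C\C/C=C(\C)I
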